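E and L compete for X.

| setting | amber | green | red | spring | dawn | dusk | summer |
|---|---|---|---|---|---|---|---|
| X | 33 mM | 33 mM | 33 mM | 33 mM | 33 mM | 33 mM | 33 mM (fed, over 20 min) |
| Q | 132 mM | 180 mM | 290 mM | 132 mM | 132 mM | 132 mM (fed, over 20 min) | 132 mM |
| J | 6.6 mM | 6.6 mM | 6.6 mM | 6.60 mM | 6.60 mM | 6.60 mM | 6.60 mM |
| temperature | 45 °C | 60 °C | 45 °C |  | 60 °C | 60 °C |  |
| remark | run made earlier | run made earlier | run made earlier | everything together at the start at 20 °C, warmed to 60 °C at 20 min | everything together at the start | all else is in the flask from the start; the feed brings no volume worth counting | the addition at 20 °C, then warmed to 60 °C; the feed brings no volume worth counting |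
| time |  |  |  | 50 min | 50 min | 50 min | 50 min |

- amber (time / min: E / %, L / %): 4.00: 0.6, 1.1; 12.0: 4.5, 0.2; 20.0: 6.2, 0.7; 30.0: 8.2, 0.3; 50.0: 13.1, 1.4; 60.0: 14.8, 1.0
- green (time / min: E / %, L / %): 4.00: 6.3, 0.4; 6.00: 9.2, 0.9; 12.0: 15.1, 0.9; 20.0: 21.4, 1.0; 30.0: 29.7, 2.4; 50.0: 41.5, 3.6
- red (time / min: E / %, L / %): 15.0: 8.5, 1.6; 30.0: 16.6, 1.7; 50.0: 24.3, 4.3; 60.0: 28.3, 4.6; 80.0: 33.2, 6.1; 120: 42.7, 7.1

(scatter of a reading: 0.5 percentage points)

- the numbers in the tables scatter by 0.5 percentage points (one standard deviation)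
- steps thought possible: X + Q -> E; X + 2 Q -> L; Q -> G; X + J -> D

1. the flask with the highest share of E in E plus L ("all alike" if they lie within 1.5 percentage points) (spring / dawn / dusk / summer / all alike)
2. share of E in E plus L at the end, spring
3. share of E in E plus L at the end, dawn
4. share of E in E plus L at the end, dusk
5. share of E in E plus L at the end, summer

1. Each step's rate carries X. The E step carries Q once and the L step twice, so dL/dE = s·Q at one temperature. Integrated, L/E = s·Q̄, where Q̄ is the mean Q weighted by the E formed. X cancels.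

2. The selectivity factor s is the L formed per E formed, per mM of Q. The last green reading, with Q taken as its charge, gives s = 4.82 × 10⁻⁴ mM⁻¹ at 60 °C. This is a reading, and its L carries the scatter of 0.5 percentage points.

3. My own reckoning with Q at the full 132 mM gives a share of 94.0%.

4. Now the opposite outcome. For flasks to part by 1.5 points, their Q̄ must differ by 35.2 mM.

5. Let f be the fraction of E formed during a Q feed. At steady X, E forms in proportion to Q during a linear Q feed, so the E-weighted mean Q of the feed is 2/3 of the charge. Then Q̄ lies below the charge by f·132 mM/3, so a Q feed needs f = 80.0%, the critical f.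

6. In dusk, with X held constant and Q rising steadily, E follows the integral of Q over time. That gives f = 25.0%, less than the critical f. My reckoning therefore says all alike.

7. The forecast also says all alike, with 94.3% for spring, 94.6% for dawn, 95.1% for dusk and 94.3% for summer, “all within 1.5 points”.

8. The flasks give all alike: spring 94.9%, dawn 95.2%, dusk 95.7%, summer 95.1%. Dusk and spring lie 0.80 points apart.

    X + Q → E (k = 0.0818 M⁻¹ min⁻¹, Ea = 73.0 kJ mol⁻¹)
    X + 2 Q → L (k = 0.0324 M⁻² min⁻¹, Ea = 51.0 kJ mol⁻¹)
    Q → G (k = 2.24 × 10⁻⁵ min⁻¹, Ea = 116 kJ mol⁻¹)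
    X + J → D (k = 4.21 M⁻¹ min⁻¹, Ea = 66.0 kJ mol⁻¹)
    (constants at 60 °C)

In spring, the E step uses Q 9.9 times as fast as the L step at 32.5 min and 10 times as fast at 50.0 min. Dusk holds 8.52% E at the end of its feed and 27.4% at 50.0 min, so its f is 31.1%, below the critical 80.0%.

The earlier runs and the new flask come from a simulation for an exercise, noise included.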